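**Assumptions (one line):** (E)-geranyl bromide and all other building blocks are commercial; the cinchona-derived catalyst is defined as the pseudo-enantiomer that gives the (2S)-flavanone.

## Retrosynthetic overview
1. Target 16 ← lipase-mediated removal of two phenolic acetates from (2S)-flavanone 15. This is neutral and base-free, so C2 and the geranyl alkene are untouched.
2. 15 ← enantioselective intramolecular 6-endo oxa-Michael closure of the C-ring from 2'-hydroxychalcone 14. This is the only stereocenter, set by a bifunctional organocatalyst.
3. 14 ← 12 ← Claisen–Schmidt condensation of acetophenone 10 with 4-hydroxybenzaldehyde (11); ring B enters here.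
4. 10 ← resorcinol (ring A) by C2 ortho-lithiation/Cu-catalysed geranylation, regiospecific C4 bromination, and Br/Li exchange–acetylation, with MOM groups as directing and protecting groups.
5. Ring order: ring A (commercial arene) → open-chain chalcone → pyranone ring C last, then deprotection.

## Route

**Step 1**
Reactants: 1 resorcinol; 2 chloromethyl methyl ether
Product: 3 1,3-bis(methoxymethoxy)benzene
Conditions: NaH (2.3 equiv), THF/DMF, 0 °C → rt
Reagents that add atoms: MOMCl (2), ClCOC
Why: Williamson-type O-alkylation of the bis-phenoxide gives the bis-MOM ether, a strong cooperative ortho-directing group for C2 lithiation.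

**Step 2**
Reactants: 3; 4 (2E)-geranyl bromide
Product: 5 2-[(2E)-3,7-dimethylocta-2,6-dien-1-yl]-1,3-bis(methoxymethoxy)benzene
Conditions: n-BuLi, THF, 0 °C, 2 h; then CuI (10 mol%), geranyl bromide, –40 °C → rt
Reagents that add atoms: geranyl bromide (4), CC(C)=CCC/C(C)=C/CBr
Why: Directed ortho-metalation occurs exclusively between the two OMOM groups. Cu(I)-catalysed SN2 (α-attack) coupling with the allylic bromide keeps the linear E-geranyl chain and avoids the branched linalyl-type product.

**Step 3**
Reactants: 5; 6 N-bromosuccinimide
Product: 7 4-bromo-2-geranyl-1,3-bis(methoxymethoxy)benzene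
Conditions: NBS (1.0 equiv), MeCN, –20 → 0 °C, dark
Reagents that add atoms: NBS (6), O=C1CCC(=O)N1Br
Why: Electrophilic aromatic bromination goes at C4, which is ortho to one OMOM and para to the other, and is far more nucleophilic than the isolated trisubstituted alkenes, which NBS in neutral MeCN does not attack.

**Step 4**
Reactants: 7; 8 N-methoxy-N-methylacetamide
Product: 9 1-{3-geranyl-2,4-bis(methoxymethoxy)phenyl}ethan-1-one
Conditions: n-BuLi (1.05 equiv), THF, –78 °C, 20 min; then Weinreb acetamide, –78 → 0 °C
Reagents that add atoms: N-methoxy-N-methylacetamide (8), CC(=O)N(C)OC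
Why: Bromine–lithium exchange is faster than any deprotonation at –78 °C and places the aryllithium exactly where Br was. The Weinreb amide stops at the ketone through a stable chelated tetrahedral intermediate.

**Step 5**
Reactants: 9
Product: 10 1-(3-geranyl-2,4-dihydroxyphenyl)ethan-1-one
Conditions: TsOH·H2O (0.3 equiv), MeOH, 45 °C, 6 h
Reagents that add atoms: none
Why: Acid-catalysed MOM acetal cleavage (trapped as CH2(OMe)2) works under conditions too mild to protonate the isolated trisubstituted alkenes. The ortho-acyl phenol is then H-bond chelated.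

**Step 6**
Reactants: 10; 11 4-hydroxybenzaldehyde
Product: 12 (2E)-1-(3-geranyl-2,4-dihydroxyphenyl)-3-(4-hydroxyphenyl)prop-2-en-1-one
Conditions: KOH (10 equiv), EtOH/H2O, 25 °C, 48 h, N2; then 2 M HCl to pH 3, 0 °C
Reagents that add atoms: 4-hydroxybenzaldehyde (11), O=Cc1ccc(O)cc1
Why: Base-mediated Claisen–Schmidt aldol condensation with E-selective dehydration. The phenolate anions suppress premature cyclisation, and any racemic flavanone formed is removed by chromatography.

**Step 7**
Reactants: 12; 13 acetic anhydride
Product: 14 (2E)-3-(4-acetoxyphenyl)-1-(4-acetoxy-3-geranyl-2-hydroxyphenyl)prop-2-en-1-one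
Conditions: Ac2O (2.2 equiv), pyridine, DMAP (5 mol%), CH2Cl2, 0 °C → rt, 3 h
Reagents that add atoms: acetic anhydride (13), CC(=O)OC(C)=O
Why: Chemoselective acylation of the two free phenols. The 2'-OH is H-bonded to the carbonyl and flanked by the geranyl group, so it stays free for cyclisation. Masking the acidic 4- and 4'-OH also prevents phenolate formation from poisoning the amine catalyst in the next step.

**Step 8**
Reactants: 14
Product: 15 (2S)-7,4'-diacetoxy-8-geranylflavanone
Conditions: 9-epi-amino-9-deoxyquinine- or 9-epi-amino-9-deoxyquinidine-derived 3,5-bis(CF3)phenyl thiourea (15 mol%, whichever pseudo-enantiomer delivers the (2S) product), toluene (0.03 M), 25 °C, 72 h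
Reagents that add atoms: none (isomerisation)
Why: Intramolecular 6-endo oxa-Michael addition. The thiourea H-bonds and activates the enone while the quinuclidine N positions the phenol, so the face of the β-carbon attacked sets C2 as (S), with that face chosen by the catalyst pseudo-enantiomer. Enantiomeric excess is checked by chiral HPLC and enriched by chiral-phase chromatography of 15 if below 95%.

**Step 9**
Reactants: 15
Product: 16 (2S)-7,4'-dihydroxy-8-geranylflavanone (target)
Conditions: Novozym 435 (immobilised Candida antarctica lipase B, a hydrolase), n-BuOH (10 equiv), MTBE, 40 °C, 48–72 h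
Reagents that add atoms: none
Why: Lipase-catalysed alcoholysis (transesterification) of both aryl acetates at neutral pH, with n-butyl acetate as the by-product. Avoiding base prevents retro-oxa-Michael ring-opening and racemisation of C2, and acid is avoided for the geranyl chain. The stereocenter is not touched.

## Compound list
1 | resorcinol | Oc1cccc(O)c1 | starting material
2 | chloromethyl methyl ether | ClCOC | starting material
3 | 1,3-bis(methoxymethoxy)benzene | COCOc1cccc(OCOC)c1 | intermediate
4 | (2E)-geranyl bromide | CC(C)=CCC/C(C)=C/CBr | starting material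
5 | 2-geranyl-1,3-bis(methoxymethoxy)benzene | CC(C)=CCC/C(C)=C/Cc1c(OCOC)cccc1OCOC | intermediate
6 | N-bromosuccinimide | O=C1CCC(=O)N1Br | starting material
7 | 4-bromo-2-geranyl-1,3-bis(methoxymethoxy)benzene | CC(C)=CCC/C(C)=C/Cc1c(OCOC)ccc(Br)c1OCOC | intermediate
8 | N-methoxy-N-methylacetamide | CC(=O)N(C)OC | starting material
9 | 1-[3-geranyl-2,4-bis(methoxymethoxy)phenyl]ethanone | CC(C)=CCC/C(C)=C/Cc1c(OCOC)ccc(C(C)=O)c1OCOC | intermediate
10 | 1-(3-geranyl-2,4-dihydroxyphenyl)ethanone | CC(C)=CCC/C(C)=C/Cc1c(O)ccc(C(C)=O)c1O | intermediate
11 | 4-hydroxybenzaldehyde | O=Cc1ccc(O)cc1 | starting material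
12 | (E)-3'-geranyl-2',4',4-trihydroxychalcone | CC(C)=CCC/C(C)=C/Cc1c(O)ccc(C(=O)/C=C/c2ccc(O)cc2)c1O | intermediate
13 | acetic anhydride | CC(=O)OC(C)=O | starting material
14 | (E)-4,4'-diacetoxy-3'-geranyl-2'-hydroxychalcone | CC(C)=CCC/C(C)=C/Cc1c(OC(C)=O)ccc(C(=O)/C=C/c2ccc(OC(C)=O)cc2)c1O | intermediate
15 | (2S)-7,4'-diacetoxy-8-geranylflavanone | CC(C)=CCC/C(C)=C/Cc1c(OC(C)=O)ccc2c1O[C@H](c1ccc(OC(C)=O)cc1)CC2=O | intermediate
16 | (2S)-7,4'-dihydroxy-8-geranylflavanone | CC(C)=CCC/C(C)=C/Cc1c(O)ccc2c1O[C@H](c1ccc(O)cc1)CC2=O | target

## Totals
Total steps: 9. Longest linear sequence: 9 (1 → 3 → 5 → 7 → 9 → 10 → 12 → 14 → 15 → 16).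

## Three steps most likely to fail
1. **Step 8 (enantioselectivity).** Phenol oxa-Michael closure is reversible, which can erode ee, and the amine could transfer acetyl groups.
   - Fallback: cyclise 14 non-selectively with NaOAc/EtOH to racemic 15, then separate the enantiomers by preparative chiral-phase HPLC/SFC and carry (S)-15 into step 9.
2. **Step 2 (geranylation).** Cu-catalysed coupling can give some SN2′ (branched) product or incomplete lithiation.
   - Fallback: transmetalate the aryllithium to ArZnCl and run a Pd(0)-catalysed Negishi coupling with geranyl chloride. Alternatively, C-geranylate resacetophenone directly (geranyl bromide, K2CO3, acetone) and separate regioisomers.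
3. **Step 9 (lipase).** The 7-OAc is hindered by the ortho geranyl group, so alcoholysis may stall at the monoacetate.
   - Fallback: chemical neutral deacetylation of 15 with hydrazinium acetate in DMF at rt (mildly acidic, not basic), followed by chromatography.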